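The dihydropyran ring is cut at C4–C4a and O1–C8a. This leaves its O1–C2–C3–C4 segment folded into a strained (R)-2,2-dialkyloxetane and the benzene ring as 4-iodo-3-methylanisole. One palladium/norbornene (Catellani-type) [4+2] annulation joins them: ortho C–H alkylation by the opened oxetane makes C4–C4a, and ipso C–O coupling of the released tertiary alkoxide makes O1–C8a. The step exploits the C8 methyl group beside C8a, which leaves C4a as the only free ortho site and forces norbornene extrusion, and the quaternary C2, whose C–O bond is never broken. The oxetane arises from a methyl ketone by asymmetric double methylene transfer; the chain stereocentres come from the chiral pool.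

Key step: step 5

Numbering: chroman locants O1, C2, C3, C4, C4a, C5–C8, C8a; side chain C1' (on C2) to C13'. The target is 2R,4'R,8'S. C8' is S only because the C11'=C12' double bond outranks the C7' branch; in space it matches natural tocopherols.

Assumption: the (R)-BINOL-derived catalyst of step 4 is taken to give the (R)-epoxide from this alkyl methyl ketone. If correlation with the diol of the step 4 fallback shows the opposite sense, the (S)-BINOL catalyst is used and nothing else changes.

Step 1
Reactants: 1 (R)-citronellyl bromide, (6R)-8-bromo-2,6-dimethyloct-2-ene; 2 (S)-3-bromo-2-methylpropan-1-ol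
Product: 5 (2R,6S)-2,6,10-trimethylundec-9-en-1-ol, via citronellylmagnesium bromide 3 (not isolated), via chloromagnesium alkoxide 4 (not isolated)
Conditions: 1, Mg, THF, 40 °C; separately 2, MeMgCl (1.0 equiv), THF, −20 °C; combine, Li2CuCl4 (5 mol %), NMP (4 equiv), THF, −20 °C to rt; 1 M HCl work-up
Reagents that add atoms: none
Why: A copper-catalysed Grignard alkyl–alkyl cross-coupling (Kochi coupling) joins C6' of 3 to C5' of 4 between two primary carbons, so the C8' and C4' stereocentres bought with 1 and 2 are carried over unchanged, and the hydroxyl group is masked in the flask as its magnesium alkoxide.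

Step 2
Reactants: 5 (2R,6S)-2,6,10-trimethylundec-9-en-1-ol
Product: 6 (6S,10R)-11-bromo-2,6,10-trimethylundec-2-ene
Conditions: CBr4, PPh3, CH2Cl2, 0 °C
Reagents that add atoms: carbon tetrabromide, BrC(Br)(Br)Br
Why: The Appel reaction replaces the primary hydroxyl group by bromide through SN2 attack on the alkoxyphosphonium salt under neutral conditions that leave the trisubstituted alkene and the adjacent C4' stereocentre untouched.

Step 3
Reactants: 6 (6S,10R)-11-bromo-2,6,10-trimethylundec-2-ene; 7 methyl vinyl ketone (but-3-en-2-one)
Product: 10 (6R,10S)-6,10,14-trimethylpentadec-13-en-2-one, via alkylmagnesium bromide 8 (not isolated), via silyl enol ether 9 (not isolated)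
Conditions: 6, Mg, THF, 45 °C; then CuBr·SMe2 (10 mol %), DMPU, TMSCl (2 equiv), 7, THF, −78 °C; 1 M HCl, THF, rt
Reagents that add atoms: none
Why: A copper-catalysed conjugate (1,4-) addition of the Grignard reagent, accelerated by TMSCl, which traps the enolate as 9 and so holds back 1,2-addition and enone polymerisation, adds the C2'–C1'–C2(=O)–CH3 unit without touching the β-stereocentre C4'.

Step 4
Reactants: 10 (6R,10S)-6,10,14-trimethylpentadec-13-en-2-one
Product: 12 (2R)-2-methyl-2-[(4R,8S)-4,8,12-trimethyltridec-11-en-1-yl]oxetane, via epoxide 11 (not isolated)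
Conditions: pre-formed salt-free dimethylsulfoxonium methylide in THF (1.2 equiv), LaLi3[(R)-binaphthoxide]3 (5 mol %), tris(2,4,6-trimethoxyphenyl)phosphine oxide (5 mol %), 5 Å molecular sieves, THF, rt; then more ylide (1.5 equiv) and catalyst (15 mol %), 45 °C
Reagents that add atoms: dimethylsulfoxonium methylide, C[S+](C)(=O)[CH2-]
Why: A catalytic asymmetric Corey–Chaykovsky epoxidation, in which the chiral lanthanum–lithium binaphthoxide binds ketone and ylide together and tells the CH3 arm from the CH2R arm, sets C2 as R in 11, and a second ylide then attacks only the epoxide CH2 and recloses by 4-exo-tet displacement of DMSO (epoxide-to-oxetane ring expansion), so that the C2–O bond persists and the faster reaction of the matched epoxide should raise the stereochemical purity of 12.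

Step 5
Reactants: 12 (2R)-2-methyl-2-[(4R,8S)-4,8,12-trimethyltridec-11-en-1-yl]oxetane; 13 4-iodo-3-methylanisole (1-iodo-4-methoxy-2-methylbenzene)
Product: 15 (2R)-6-methoxy-2,8-dimethyl-2-[(4R,8S)-4,8,12-trimethyltridec-11-en-1-yl]chroman, via iodo alcohol 14 (not isolated)
Conditions: Pd(OAc)2 (10 mol %), XPhos (20 mol %), norbornene (1 equiv), Bu4NI (50 mol %), pivalic acid (30 mol %), K2CO3 (3 equiv), NMP, 100 °C, argon, 13 added slowly by syringe pump
Reagents that add atoms: none
Why: Proposed new method: zerovalent palladium inserts into the C–I bond of 13, norbornene carbopalladation and carbonate-assisted palladation of the only free ortho C–H give the aryl–norbornyl palladacycle, and this electron-rich divalent palladium centre takes up the primary C–I bond of 14 (formed reversibly by iodide attack at the unhindered O–CH2 carbon of the strained oxetane 12, with release of roughly 25 kcal/mol of ring strain) in an SN2-type oxidative addition, after which reductive elimination from tetravalent palladium makes C4–C4a. With the C8 methyl group and the new chain now flanking the palladium-bearing carbon, norbornene leaves by β-carbon elimination, and the tethered tertiary alkoxide binds divalent palladium and forms O1–C8a by C–O reductive elimination, which returns zerovalent palladium. The closest known reaction types are the palladium/norbornene [3+2] annulation of aryl iodides with epoxides to 2,3-dihydrobenzofurans, the ortho-alkylation/ipso-amination with bromoalkylamines to tetrahydroquinolines and the palladium-catalysed cyclisation of aryl halides bearing tertiary alcohols to 2,2-dialkylchromans; an oxetane as the four-atom partner is the untested part. The dihydropyran ring closes as a formal [4+2] annulation whose ring-closing event is reductive elimination from a seven-membered oxapalladacycle. No stereocentre is made: the C2–O1 bond of 12 is never broken, so C2 stays R, and C4' and C8' are remote spectators. The step needs site selectivity on the arene (secured by the C8 methyl group, which blocks one ortho position), opening of the oxetane at CH2 and not at the quaternary carbon (secured by the SN2 character of iodide attack under basic conditions free of Lewis acid), C–O coupling ahead of reduction (secured by a tertiary alkoxide without hydrogen on the carbinol carbon and by the bulky biarylphosphine) and an untouched C11'=C12' alkene (too hindered for migratory insertion).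

Step 6
Reactants: 15 (2R)-6-methoxy-2,8-dimethyl-2-[(4R,8S)-4,8,12-trimethyltridec-11-en-1-yl]chroman
Product: 16 (2R)-2,8-dimethyl-2-[(4R,8S)-4,8,12-trimethyltridec-11-en-1-yl]chroman-6-ol (target)
Conditions: NaSEt (5 equiv), DMF, 130 °C, argon; cold 1 M HCl work-up under argon
Reagents that add atoms: none
Why: Thiolate demethylation is an SN2 attack of the soft nucleophile on the unhindered O–CH3 carbon, which frees the C6 phenol while the tertiary O1–C2 ether, the C11'=C12' alkene and all three stereocentres cannot react.

Compound list
1 | (R)-citronellyl bromide, (6R)-8-bromo-2,6-dimethyloct-2-ene | CC(C)=CCC[C@@H](C)CCBr | starting material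
2 | (S)-3-bromo-2-methylpropan-1-ol | BrC[C@@H](C)CO | starting material
3 | (R)-citronellylmagnesium bromide | CC(C)=CCC[C@@H](C)CC[Mg]Br | intermediate
4 | chloromagnesium (S)-3-bromo-2-methylpropan-1-olate | BrC[C@@H](C)CO[Mg]Cl | intermediate
5 | (2R,6S)-2,6,10-trimethylundec-9-en-1-ol | CC(C)=CCC[C@@H](C)CCC[C@@H](C)CO | intermediate
6 | (6S,10R)-11-bromo-2,6,10-trimethylundec-2-ene | CC(C)=CCC[C@@H](C)CCC[C@@H](C)CBr | intermediate
7 | methyl vinyl ketone | C=CC(C)=O | starting material
8 | [(2R,6S)-2,6,10-trimethylundec-9-en-1-yl]magnesium bromide | CC(C)=CCC[C@@H](C)CCC[C@@H](C)C[Mg]Br | intermediate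
9 | trimethylsilyl enol ether of 10 (2-silyloxy-2-ene, E/Z mixture) | CC(C)=CCC[C@@H](C)CCC[C@@H](C)CCC=C(C)O[Si](C)(C)C | intermediate
10 | (6R,10S)-6,10,14-trimethylpentadec-13-en-2-one | CC(C)=CCC[C@@H](C)CCC[C@@H](C)CCCC(C)=O | intermediate
11 | (2R)-2-methyl-2-[(4R,8S)-4,8,12-trimethyltridec-11-en-1-yl]oxirane | CC(C)=CCC[C@@H](C)CCC[C@@H](C)CCC[C@]1(C)CO1 | intermediate
12 | (2R)-2-methyl-2-[(4R,8S)-4,8,12-trimethyltridec-11-en-1-yl]oxetane | CC(C)=CCC[C@@H](C)CCC[C@@H](C)CCC[C@]1(C)CCO1 | intermediate
13 | 4-iodo-3-methylanisole | COc1ccc(I)c(C)c1 | starting material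
14 | (3R,7R,11S)-1-iodo-3,7,11,15-tetramethylhexadec-14-en-3-ol | CC(C)=CCC[C@@H](C)CCC[C@@H](C)CCC[C@@](C)(O)CCI | intermediate
15 | (2R)-6-methoxy-2,8-dimethyl-2-[(4R,8S)-4,8,12-trimethyltridec-11-en-1-yl]chroman | CC(C)=CCC[C@@H](C)CCC[C@@H](C)CCC[C@]1(C)CCc2cc(OC)cc(C)c2O1 | intermediate
16 | (2R)-2,8-dimethyl-2-[(4R,8S)-4,8,12-trimethyltridec-11-en-1-yl]chroman-6-ol | CC(C)=CCC[C@@H](C)CCC[C@@H](C)CCC[C@]1(C)CCc2cc(O)cc(C)c2O1 | target

Total step count: 6
Longest linear sequence: 6 steps (1 → 5 → 6 → 10 → 12 → 15 → 16)

Steps most likely to fail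

1. Step 5.
- What may go wrong: the oxetane may open too slowly. Self-coupling of the aryl iodide at the palladacycle, loss of HI from the opened chain, or Grob-type fragmentation of the iodoalkoxide could then overtake the alkylation.
- Fallback (known chemistry): it sets out from epoxide 11, which is isolated when step 4 is stopped after the first methylene transfer, and comes back at 15. Commercial 4-bromo-3,5-dimethylanisole F1 is monobrominated at one of its two equivalent methyl groups (NBS, AIBN, PhCF3, reflux; Wohl–Ziegler bromination) to 2-bromo-1-(bromomethyl)-5-methoxy-3-methylbenzene F2. Mg in Et2O at 0 °C inserts only into the benzylic C–Br bond and gives (2-bromo-5-methoxy-3-methylbenzyl)magnesium bromide F3. F3 opens 11 at its CH2 terminus (CuI 10 mol %, THF, −30 °C, dilute HCl work-up) to the bromoaryl tertiary alcohol F4. Palladium-catalysed intramolecular etherification (Pd(OAc)2, t-BuXPhos, Cs2CO3, toluene, 90 °C) then closes O1–C8a with retention at C2 and gives 15.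

2. Step 4.
- What may go wrong: the catalyst may discriminate poorly between the CH3 and the long CH2R arm of the ketone, or the second methylene transfer may stall.
- Fallback: it sets out from ketone 10 and comes back at oxetane 12.
  - Horner–Wadsworth–Emmons olefination (triethyl phosphonoacetate, NaH, THF) and chromatographic removal of the Z isomer give ethyl (2E,7R,11S)-3,7,11,15-tetramethylhexadeca-2,14-dienoate F5.
  - i-Bu2AlH (CH2Cl2, −78 °C) gives the allylic alcohol F6.
  - Sharpless asymmetric epoxidation (Ti(OiPr)4, D-(−)-diethyl tartrate, t-BuOOH, 4 Å molecular sieves, CH2Cl2, −20 °C) touches only the allylic alkene and gives the (2R,3R)-epoxy alcohol F7.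
  - NaAlH2(OCH2CH2OMe)2 (THF, 0 °C) delivers hydride to the less substituted epoxide carbon and gives the (3R)-1,3-diol F8.
  - TsCl in pyridine sulfonylates only the primary hydroxyl group to the monotosylate F9.
  - KOt-Bu (THF, rt) closes 12 by 4-exo-tet Williamson displacement, with the C–O bond at the quaternary centre untouched.

3. Step 3.
- What may go wrong: the enone may polymerise, and 1,2-addition of the Grignard reagent may compete.
- Fallback: it sets out from alkylmagnesium bromide 8 (made from 6 as in step 3) and comes back at ketone 10. Substitution replaces conjugate addition. Li2CuCl4-catalysed coupling (THF, 0 °C) with commercial 2-(2-bromoethyl)-2-methyl-1,3-dioxolane F10 gives the ketal F11, and PPTS in aqueous acetone at 50 °C unmasks 10.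

Further compounds
F1 | step 5 | 4-bromo-3,5-dimethylanisole (commercial) | COc1cc(C)c(Br)c(C)c1
F2 | step 5 | 2-bromo-1-(bromomethyl)-5-methoxy-3-methylbenzene | COc1cc(C)c(Br)c(CBr)c1
F3 | step 5 | (2-bromo-5-methoxy-3-methylbenzyl)magnesium bromide | COc1cc(C)c(Br)c(C[Mg]Br)c1
F4 | step 5 | (3R,7R,11S)-1-(2-bromo-5-methoxy-3-methylphenyl)-3,7,11,15-tetramethylhexadec-14-en-3-ol | CC(C)=CCC[C@@H](C)CCC[C@@H](C)CCC[C@@](C)(O)CCc1cc(OC)cc(C)c1Br
F5 | step 4 | ethyl (2E,7R,11S)-3,7,11,15-tetramethylhexadeca-2,14-dienoate | CC(C)=CCC[C@@H](C)CCC[C@@H](C)CCC/C(C)=C/C(=O)OCC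
F6 | step 4 | (2E,7R,11S)-3,7,11,15-tetramethylhexadeca-2,14-dien-1-ol | CC(C)=CCC[C@@H](C)CCC[C@@H](C)CCC/C(C)=C/CO
F7 | step 4 | [(2R,3R)-3-methyl-3-[(4R,8S)-4,8,12-trimethyltridec-11-en-1-yl]oxiran-2-yl]methanol | CC(C)=CCC[C@@H](C)CCC[C@@H](C)CCC[C@@]1(C)O[C@@H]1CO
F8 | step 4 | (3R,7R,11S)-3,7,11,15-tetramethylhexadec-14-ene-1,3-diol | CC(C)=CCC[C@@H](C)CCC[C@@H](C)CCC[C@@](C)(O)CCO
F9 | step 4 | (3R,7R,11S)-3-hydroxy-3,7,11,15-tetramethylhexadec-14-en-1-yl 4-methylbenzenesulfonate | CC(C)=CCC[C@@H](C)CCC[C@@H](C)CCC[C@@](C)(O)CCOS(=O)(=O)c1ccc(C)cc1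
F10 | step 3 | 2-(2-bromoethyl)-2-methyl-1,3-dioxolane (commercial) | CC1(CCBr)OCCO1
F11 | step 3 | 2-methyl-2-[(4R,8S)-4,8,12-trimethyltridec-11-en-1-yl]-1,3-dioxolane | CC(C)=CCC[C@@H](C)CCC[C@@H](C)CCCC1(C)OCCO1
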